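## Retrosynthetic overview

- **Rings** are formed last, in one operation, from an acyclic (R)-bromohydrin triene: Br+ on the terminal alkene closes ring A first (C5a–C6 bond), then the C2 hydroxyl closes the oxepene (O1–C9a bond). Anti addition across a Z alkene gives the cis fusion.
- **C2–CH2Br**: bromide opening of a terminal epoxide whose stereocentre is purchased.
- **Key disconnection**: the CH2–OH bond on C3 and the C3=C4 geometry come from a [2,3]-sigmatropic (Mislow–Evans) shift of an allylic sulfoxide.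
- **C4–C5**: alkylation of an α-phenylsulfanyl ketone enolate with a neryl halide; the carbon that becomes CH2OH comes from ketone methylenation.
- **Carbon sources**: nerol (C5, C5a, C6–C9, C9a, three methyls, Z alkene), methyl (S)-glycidate (O1, C2, C3, CH2Br carbon), PhSCH2Li (C4), Cp2TiMe2 (CH2OH carbon).

Assumption: the SMILES is read literally, i.e. the cis-fused (2R,5aR,7S,9aS) isomer (9a-CH3 and 5a-H on the same face) is the target; 1-benzoxepine locants are used for it throughout.

## Route

Step 1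
Reactants: 1 nerol, (2Z)-3,7-dimethylocta-2,6-dien-1-ol
Product: 2 neryl bromide, (2Z)-1-bromo-3,7-dimethylocta-2,6-diene
Conditions: PBr3 (0.4 equiv), Et2O, −10 °C
Reagents that add atoms: phosphorus tribromide, BrP(Br)Br
Why: SN2 bromination of the primary allylic alcohol through its phosphite ester at low temperature keeps the Z alkene and avoids allylic transposition; no stereocentre is involved.

Step 2
Reactants: 3 methyl (2S)-oxirane-2-carboxylate [methyl (S)-glycidate]; 2 neryl bromide
Product: 5 (4Z)-5,9-dimethyl-1-[(2S)-oxiran-2-yl]-2-(phenylsulfanyl)deca-4,8-dien-1-one (both C2 epimers), via lithium enolate 4 (not isolated)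
Conditions: PhSCH2Li (2.05 equiv; from PhSCH3, n-BuLi, DABCO, THF, 0 °C), THF, −78 °C; then 2, DMPU, −78 → 0 °C
Reagents that add atoms: (phenylsulfanyl)methyllithium, [Li]CSc1ccccc1
Why: Nucleophilic acyl substitution of the ester (the second equivalent deprotonates the acidic α-thio ketone, which stops over-addition) followed by SN2 C-alkylation of that enolate by the allylic bromide; the non-enolisable epoxide centre is untouched and the new C–S centre is a mixture that is erased in step 4.

Step 3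
Reactants: 5 (4Z)-5,9-dimethyl-1-[(2S)-oxiran-2-yl]-2-(phenylsulfanyl)deca-4,8-dien-1-one
Product: 6 (2R)-2-[(5Z)-6,10-dimethyl-3-(phenylsulfanyl)undeca-1,5,9-trien-2-yl]oxirane (both C3 epimers)
Conditions: Cp2TiMe2 (3 equiv), toluene/THF, 65 °C, dark
Reagents that add atoms: dimethyltitanocene Cp2TiMe2, [CH3-].[CH3-].[Ti+4].c1cc[cH-]c1.c1cc[cH-]c1
Why: Petasis methylenation (Cp2Ti=CH2 adds to the C=O and cycloreverts) is non-basic, so the enolisable α-thio ketone and the epoxide survive; no stereocentre is formed or touched (the descriptor changes to R only because the CIP ranking changes).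

Step 4
Reactants: 6 (2R)-2-[(5Z)-6,10-dimethyl-3-(phenylsulfanyl)undeca-1,5,9-trien-2-yl]oxirane
Product: 9 (2Z,5Z)-6,10-dimethyl-2-[(2R)-oxiran-2-yl]undeca-2,5,9-trien-1-ol, via allylic sulfoxide 7 (not isolated), via sulfenate ester 8 (not isolated)
Conditions: mCPBA (1.0 equiv), CH2Cl2, −78 °C; then P(OMe)3 (3 equiv), MeOH, −78 → 25 °C
Reagents that add atoms: 3-chloroperoxybenzoic acid (mCPBA), OOC(=O)c1cccc(Cl)c1
Why: Chemoselective S-oxidation, then Mislow–Evans [2,3]-sigmatropic rearrangement to the sulfenate, which the thiophile cleaves; the C–O bond forms at the CH2 terminus and the chain sits pseudo-equatorial in the five-membered transition state, so it ends trans to CH2OH (2Z by CIP), while the epoxide centre is untouched.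

Step 5
Reactants: 9 (2Z,5Z)-6,10-dimethyl-2-[(2R)-oxiran-2-yl]undeca-2,5,9-trien-1-ol
Product: 10 (2R,3Z,6Z)-1-bromo-3-(hydroxymethyl)-7,11-dimethyldodeca-3,6,10-trien-2-ol
Conditions: LiBr (3 equiv), AcOH (3 equiv), THF, 20 °C
Reagents that add atoms: lithium bromide, [Li+].[Br-]
Why: Halohydrin formation by SN2 opening of the monosubstituted epoxide at the primary carbon under weakly acidic, non-ionising conditions; the carbinol carbon is not attacked, so its configuration is retained.

Step 6
Reactants: 10 (2R,3Z,6Z)-1-bromo-3-(hydroxymethyl)-7,11-dimethyldodeca-3,6,10-trien-2-ol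
Product: 11 [(2R,5aR,7S,9aS)-7-bromo-2-(bromomethyl)-6,6,9a-trimethyl-2,5,5a,6,7,8,9,9a-octahydro-1-benzoxepin-3-yl]methanol (target)
Conditions: Et2SBr·SbCl5Br (BDSB, 1.1 equiv), MeNO2, −25 °C, 5 min; then aq. Na2SO3/NaHCO3
Reagents that add atoms: bromodiethylsulfonium bromopentachloroantimonate (BDSB), CC[S+](Br)CC.Br[Sb-](Cl)(Cl)(Cl)(Cl)Cl
Why: Bromonium-initiated cation–olefin bicyclisation in which C5a–C6 bond formation and hydroxyl capture at C9a are an anti addition across the Z alkene through a chair, giving equatorial Br at C7 and the cis fusion, while the purchased C2 centre selects the alkene face because only one chair-like oxepene closure keeps CH2Br pseudo-equatorial; the CH2OH group is trans to the chain and cannot reach C9a.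

## Compound list

1 | nerol, (2Z)-3,7-dimethylocta-2,6-dien-1-ol | CC(C)=CCC/C(C)=C\CO | starting material
2 | neryl bromide, (2Z)-1-bromo-3,7-dimethylocta-2,6-diene | CC(C)=CCC/C(C)=C\CBr | intermediate
3 | methyl (2S)-oxirane-2-carboxylate | COC(=O)[C@@H]1CO1 | starting material
4 | lithium 1-[(2S)-oxiran-2-yl]-2-(phenylsulfanyl)ethen-1-olate | [Li+].[O-]C(=CSc1ccccc1)[C@@H]1CO1 | intermediate
5 | (4Z)-5,9-dimethyl-1-[(2S)-oxiran-2-yl]-2-(phenylsulfanyl)deca-4,8-dien-1-one (C2 epimers) | CC(C)=CCC/C(C)=C\CC(Sc1ccccc1)C(=O)[C@@H]1CO1 | intermediate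
6 | (2R)-2-[(5Z)-6,10-dimethyl-3-(phenylsulfanyl)undeca-1,5,9-trien-2-yl]oxirane (C3 epimers) | CC(C)=CCC/C(C)=C\CC(Sc1ccccc1)C(=C)[C@@H]1CO1 | intermediate
7 | (2R)-2-[(5Z)-6,10-dimethyl-3-(phenylsulfinyl)undeca-1,5,9-trien-2-yl]oxirane (diastereomer mixture) | CC(C)=CCC/C(C)=C\CC(S(=O)c1ccccc1)C(=C)[C@@H]1CO1 | intermediate
8 | (2R)-2-{(2Z,5Z)-6,10-dimethyl-1-[(phenylsulfanyl)oxy]undeca-2,5,9-trien-2-yl}oxirane | CC(C)=CCC/C(C)=C\C/C=C(/COSc1ccccc1)[C@@H]1CO1 | intermediate
9 | (2Z,5Z)-6,10-dimethyl-2-[(2R)-oxiran-2-yl]undeca-2,5,9-trien-1-ol | CC(C)=CCC/C(C)=C\C/C=C(/CO)[C@@H]1CO1 | intermediate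
10 | (2R,3Z,6Z)-1-bromo-3-(hydroxymethyl)-7,11-dimethyldodeca-3,6,10-trien-2-ol | CC(C)=CCC/C(C)=C\C/C=C(/CO)[C@@H](O)CBr | intermediate
11 | [(2R,5aR,7S,9aS)-7-bromo-2-(bromomethyl)-6,6,9a-trimethyl-2,5,5a,6,7,8,9,9a-octahydro-1-benzoxepin-3-yl]methanol | CC1(C)[C@H]2CC=C(CO)[C@H](CBr)O[C@@]2(C)CC[C@@H]1Br | target

## Step count and risks

Total steps: 6. Longest linear sequence: 6 (1 → 2 → 5 → 6 → 9 → 10 → 11); 5 from the chiral ester 3.

**Step 6 (most likely to fail).** Closing a seven-membered ether on the tertiary cation competes with proton loss, and the face selection rests only on the remote C2 centre, so yield and diastereomer ratio are uncertain. The fallback sets out from 10 and returns at 11. Compound 10 is cyclised with Hg(OCOCF3)2 in MeNO2 at −20 °C, a softer and reversible initiator with the same anti addition, to the C7 organomercuric trifluoroacetate F1. Aqueous KBr exchanges it to the organomercuric bromide F2. Bromodemercuration of F2 with Br2, LiBr and pyridine under O2 at 0 °C puts bromine on C7 and gives 11; the equatorial epimer is favoured and the axial one is removed by chromatography.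

**Step 5.** Bromide may attack the allylic C2 position, directly or with allylic shift, instead of the primary carbon, which would lose regio- and stereochemical integrity. The fallback sets out from 5 and returns at 10. The epoxide is opened earlier, while the carbinol carbon is still α to the ketone and cannot ionise: LiBr/AcOH/THF converts 5 into the bromohydrin ketone F3. Methylenation with Cp2TiMe2 (one extra equivalent for the free hydroxyl) gives the bromohydrin allyl sulfide F4. mCPBA at −78 °C gives the allylic sulfoxide F5, which rearranges to the sulfenate ester F6; P(OMe)3 in MeOH cleaves F6 to 10.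

**Step 3.** The hindered, enolisable α-thio epoxy ketone may react sluggishly or decompose at 65 °C. The fallback sets out from 3 and returns at 7. The 1,1-disubstituted alkene is built first by Peterson chemistry: 3 with Me3SiCH2MgCl/CeCl3 (THF, −78 → 20 °C) gives the bis(silylmethyl) carbinol F7, which loses Me3SiOH on silica gel to give the allylsilane F8. PhSCl (CH2Cl2, −78 °C) replaces silicon with allyl transposition to give the allyl sulfide F9, and mCPBA at −78 °C gives the allyl sulfoxide F10. Its anion (LiN(i-Pr)2, THF, −78 °C) is alkylated at the α-carbon by 2 to give 7, which is carried on with P(OMe)3/MeOH as in step 4.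

## Further compounds

F1 | step 6 | [(2R,5aR,7S,9aS)-2-(bromomethyl)-3-(hydroxymethyl)-6,6,9a-trimethyl-2,5,5a,6,7,8,9,9a-octahydro-1-benzoxepin-7-yl]mercury trifluoroacetate | CC1(C)[C@H]2CC=C(CO)[C@H](CBr)O[C@@]2(C)CC[C@@H]1[Hg]OC(=O)C(F)(F)F
F2 | step 6 | bromo[(2R,5aR,7S,9aS)-2-(bromomethyl)-3-(hydroxymethyl)-6,6,9a-trimethyl-2,5,5a,6,7,8,9,9a-octahydro-1-benzoxepin-7-yl]mercury | CC1(C)[C@H]2CC=C(CO)[C@H](CBr)O[C@@]2(C)CC[C@@H]1[Hg]Br
F3 | step 5 | (2R,6Z)-1-bromo-2-hydroxy-7,11-dimethyl-4-(phenylsulfanyl)dodeca-6,10-dien-3-one | CC(C)=CCC/C(C)=C\CC(Sc1ccccc1)C(=O)[C@@H](O)CBr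
F4 | step 5 | (2R,6Z)-1-bromo-7,11-dimethyl-3-methylidene-4-(phenylsulfanyl)dodeca-6,10-dien-2-ol | CC(C)=CCC/C(C)=C\CC(Sc1ccccc1)C(=C)[C@@H](O)CBr
F5 | step 5 | (2R,6Z)-1-bromo-7,11-dimethyl-3-methylidene-4-(phenylsulfinyl)dodeca-6,10-dien-2-ol | CC(C)=CCC/C(C)=C\CC(S(=O)c1ccccc1)C(=C)[C@@H](O)CBr
F6 | step 5 | (2R,3Z,6Z)-1-bromo-7,11-dimethyl-3-{[(phenylsulfanyl)oxy]methyl}dodeca-3,6,10-trien-2-ol | CC(C)=CCC/C(C)=C\C/C=C(/COSc1ccccc1)[C@@H](O)CBr
F7 | step 3 | 2-[(2S)-oxiran-2-yl]-1,3-bis(trimethylsilyl)propan-2-ol | C[Si](C)(C)CC(O)(C[Si](C)(C)C)[C@@H]1CO1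
F8 | step 3 | trimethyl{2-[(2R)-oxiran-2-yl]prop-2-en-1-yl}silane | C=C(C[Si](C)(C)C)[C@@H]1CO1
F9 | step 3 | (2R)-2-[3-(phenylsulfanyl)prop-1-en-2-yl]oxirane | C=C(CSc1ccccc1)[C@@H]1CO1
F10 | step 3 | (2R)-2-[3-(phenylsulfinyl)prop-1-en-2-yl]oxirane | C=C(CS(=O)c1ccccc1)[C@@H]1CO1
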